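**Plan**
- Retrosynthetic cuts: the two acetates; C12–C13 (sp3–sp2 cross-coupling), which releases the C13–C16 unit; the C7=C8 alkene back to a C7 ketone; ring A at C1–C2 and C4–C5; ring B at C5–C10 and C8–C9 (Diels–Alder).
- Forward order: ring B first (cycloaddition, then enone). Ring A follows in one [3+3] annulation with a C2–C3–C4(CH3)2 linchpin. C5 and C7 are then adjusted, and the side chain comes last.
- Enabling feature: on ring B the formyl carbon C1 (on quaternary C10) and the enone β-carbon C5 are 1,3-related. A three-carbon unit with an ylide at C2 and a latent tertiary radical at C4 therefore closes ring A and builds the gem-dimethyl carbon C4 next to C5 and C10.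
- Stereochemistry: C9 and C10 come from a catalytic enantioselective Diels–Alder reaction (E-enal geometry gives the relative configuration, the catalyst the absolute one). C5 is relayed from C10 by α-face hydrogenation of a Δ5-7-one. C14 is bought as (R)-glyceraldehyde acetonide.

Key step: step 6

Assumption: atoms carry labdane numbers (C1–C20) throughout, and the oxazaborolidinium catalyst is taken as whichever antipode exposes the enal face that leads to the 10β-methyl series; both antipodes are equally available.

**Route** (TBS = tert-butyldimethylsilyl)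

Step 1
Reactants: 1 3-[(tert-butyldimethylsilyl)oxy]propanal; 2 2-(triphenyl-λ5-phosphanylidene)propanal
Product: 3 (E)-5-[(tert-butyldimethylsilyl)oxy]-2-methylpent-2-enal
Conditions: toluene, 80 °C
Reagents that add atoms: none
Why: Wittig olefination with a stabilised ylide gives the E-trisubstituted enal, whose geometry is later read out as the C9/C10 relative configuration.

Step 2
Reactants: 4 pent-1-en-3-one
Product: 5 (Z)-tert-butyl(dimethyl)(penta-1,3-dien-3-yloxy)silane
Conditions: TBSOTf, Et3N, Et2O, 0 °C
Reagents that add atoms: tert-butyldimethylsilyl trifluoromethanesulfonate, CC(C)(C)[Si](C)(C)OS(=O)(=O)C(F)(F)F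
Why: Soft enolisation and O-silylation of the ethyl ketone gives the 2-silyloxydiene as the Z enol ether, which places the C8 methyl on the outside of the s-cis diene.

Step 3
Reactants: 3 (E)-5-[(tert-butyldimethylsilyl)oxy]-2-methylpent-2-enal; 5 (Z)-tert-butyl(dimethyl)(penta-1,3-dien-3-yloxy)silane
Product: 6 4-(TBSO)-6-[2-(TBSO)ethyl]-1,5-dimethylcyclohex-3-ene-1-carbaldehyde (ring B; C10 methyl and C9 chain cis, both β; CHO α; C8 epimers)
Conditions: 3,3-diphenyl-1-(o-tolyl)oxazaborolidine·Tf2NH (20 mol %) of the enantiomeric series that gives 6, CH2Cl2, −78 → −40 °C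
Reagents that add atoms: none
Why: Catalytic enantioselective Diels–Alder reaction: the silyloxy group makes C8 the nucleophilic diene terminus so that it bonds to the enal β-carbon C9 and C5 bonds to C10 (para rule), suprafacial addition turns the E-geometry of 3 into the cis relation of C9 chain and C10 methyl, the boron-bound formyl group exposes one enal face and so sets the absolute configuration of C9 and C10, and C8 is of no consequence because it later becomes sp2.

Step 4
Reactants: 6 the Diels–Alder adduct
Product: 7 6-[2-(TBSO)ethyl]-1,5-dimethyl-4-oxocyclohex-2-ene-1-carbaldehyde (C10 methyl and C9 chain β; C8 epimers)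
Conditions: Pd(OAc)2 (1.1 equiv), MeCN, rt → 40 °C
Reagents that add atoms: none
Why: Saegusa–Ito oxidation: the Pd(II) enolate forms at C6, where the silyl enol ether stood, and β-hydride elimination from C5 places the enone regiospecifically at C5=C6–C7=O.

Step 5
Reactants: 8 3,3-dimethyloxolan-2-one
Product: 9 (3-carboxy-3-methylbutyl)triphenylphosphonium bromide
Conditions: Ph3P·HBr, neat, 160 °C
Reagents that add atoms: triphenylphosphine hydrobromide, [Br-].[PH+](c1ccccc1)(c1ccccc1)c1ccccc1
Why: Acid-assisted SN2 opening of the γ-lactone at its primary O–CH2 carbon by triphenylphosphine (phosphonium salt formation) gives the ω-carboxyalkyl salt with no by-product.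

Step 6
Reactants: 7 the enone aldehyde; 9 (3-carboxy-3-methylbutyl)triphenylphosphonium bromide
Product: 12 12-(TBSO)-13,14,15,16-tetranor-5β-labd-1-en-7-one (cis-fused; 9α-H; 10β-CH3; C8 epimers), via ylide carboxylate 10 (not isolated), via Z-alkenoate 11 (not isolated)
Conditions: 9, KHMDS (2 equiv per 9), THF, −78 → 0 °C; 7, −78 °C → rt, dark; then DMF–H2O, 4CzIPN (2 mol %), 450 nm LED, rt, same flask
Reagents that add atoms: none
Why: Proposed new method: reagent 9 is a C2–C3–C4 linchpin with an ylide precursor at C2 and a latent tertiary radical (the carboxylate) at C4, and ring B of 7 offers the matching pair, the non-enolisable formyl carbon C1 and the enone β-carbon C5, set 1,3 across quaternary C10. In the dark the unstabilised ylide 10 olefinates only the aldehyde (kinetic oxaphosphetane, Z-alkene), which forms C1=C2 and leaves carboxylate 11; on irradiation the excited dye oxidises the carboxylate, CO2 is lost, the nucleophilic C4 radical adds to C5, and the α-acyl radical is reduced by the reduced dye to the enolate and protonated by water, so the second half is redox-neutral. The closest known reaction types are the Z-selective Wittig reaction of ω-carboxyalkyl ylides and the photoredox decarboxylative Giese addition of tertiary acids, and only their merger through one bifunctional reagent in one flask is new. Ring A closes in the 6-exo-trig mode, since 7-endo attack at C6 is polarity-mismatched and 3-exo closure onto C1=C2 is reversible, and only the Z-alkene can reach C5. The new stereocentre C5 is controlled by C10, because the tether on C10 can reach only the enone face on which C1 lies, so the cis-fused 5β-H isomer is expected; this centre is provisional and is reset in steps 7 and 8. The step needs aldehyde-over-enone selectivity in the olefination (secured by the more electrophilic CHO at low temperature) and cyclisation ahead of radical quenching (secured by intramolecularity and the absence of an H-atom donor).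

Step 7
Reactants: 12 the cis-fused ketone
Product: 14 12-(TBSO)-13,14,15,16-tetranorlabda-1,5-dien-7-one (9α-H; 10β-CH3; C8 epimers), via lithium enolate 13 (not isolated)
Conditions: LDA, THF, −78 °C; then PhS(Cl)=N-t-Bu, −78 °C
Reagents that add atoms: none
Why: Mukaiyama dehydrogenation: kinetic deprotonation takes the C6 methylene rather than the methyl-bearing C8, and the sulfinimidoyl adduct eliminates towards C5, which restores the C5=C6 enone and erases the provisional C5 centre.

Step 8
Reactants: 14 the dienone
Product: 15 12-(TBSO)-13,14,15,16-tetranor-5α-labdan-7-one (trans-fused; 9α-H; 10β-CH3; C8 epimers)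
Conditions: H2 (3 bar), 10 % Pd/C, EtOAc, rt
Reagents that add atoms: none
Why: Heterogeneous catalytic hydrogenation saturates C1=C2 and the enone C5=C6, and hydrogen reaches C5 from the α-face because the β-face is screened by the C10 methyl and the β-methyl on C4, the outcome known for Δ5-7-oxo steroids, so the trans ring fusion (5α-H) is relayed from C10.

Step 9
Reactants: 15 the trans-fused ketone
Product: 16 12-(TBSO)-13,14,15,16-tetranorlabd-7-en-7-yl trifluoromethanesulfonate
Conditions: Tf2O, 2,6-di-tert-butyl-4-methylpyridine, CH2Cl2, 0 °C → rt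
Reagents that add atoms: trifluoromethanesulfonic anhydride, O=S(=O)(OS(=O)(=O)C(F)(F)F)C(F)(F)F
Why: Enol triflate formation through an O-triflyl oxocarbenium ion loses the proton that gives the more substituted alkene, and enolisation towards C6 is further disfavoured next to the ring fusion and the C4 methyls, so the C7=C8 triflate is expected from either C8 epimer.

Step 10
Reactants: 16 the enol triflate
Product: 17 12-(TBSO)-13,14,15,16-tetranorlabd-7-ene
Conditions: Pd(OAc)2 (5 mol %), PPh3, HCO2H, Et3N, DMF, 60 °C
Reagents that add atoms: none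
Why: Palladium-catalysed formate hydrogenolysis of a vinyl triflate replaces OTf by H without moving the C7=C8 double bond.

Step 11
Reactants: 17 the silyl ether
Product: 18 13,14,15,16-tetranorlabd-7-en-12-ol
Conditions: TBAF, THF, rt
Reagents that add atoms: none
Why: Fluoride-induced desilylation frees the primary alcohol and touches nothing else.

Step 12
Reactants: 18 13,14,15,16-tetranorlabd-7-en-12-ol
Product: 19 12-iodo-13,14,15,16-tetranorlabd-7-ene
Conditions: I2, PPh3, imidazole, CH2Cl2, 0 °C → rt
Reagents that add atoms: iodine, II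
Why: Appel-type iodination converts the unhindered primary alcohol by SN2 on the alkoxyphosphonium ion under conditions that leave the trisubstituted alkene alone.

Step 13
Reactants: 20 (R)-2,2-dimethyl-1,3-dioxolane-4-carbaldehyde
Product: 21 (S)-4-ethynyl-2,2-dimethyl-1,3-dioxolane
Conditions: dimethyl (1-diazo-2-oxopropyl)phosphonate, K2CO3, MeOH, 0 °C → rt
Reagents that add atoms: dimethyl (1-diazo-2-oxopropyl)phosphonate, COP(=O)(OC)C(=[N+]=[N-])C(C)=O
Why: Ohira–Bestmann (Seyferth–Gilbert) homologation turns the aldehyde into the terminal alkyne under mild carbonate conditions that keep the α-alkoxy stereocentre (the later C14).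

Step 14
Reactants: 21 (S)-4-ethynyl-2,2-dimethyl-1,3-dioxolane
Product: 23 (R)-4-(1-bromoethenyl)-2,2-dimethyl-1,3-dioxolane, via internal vinylalane 22 (not isolated)
Conditions: Ni(dppp)Cl2 (3 mol %), DIBAL-H, THF, 0 °C → rt; then NBS, 0 °C
Reagents that add atoms: N-bromosuccinimide, O=C1CCC(=O)N1Br
Why: Nickel-catalysed α-selective (Markovnikov) hydroalumination of the terminal alkyne puts aluminium on the internal carbon, and bromodealumination gives the 2-bromo-1-alkene without touching the stereocentre.

Step 15
Reactants: 19 12-iodo-13,14,15,16-tetranorlabd-7-ene; 23 (R)-4-(1-bromoethenyl)-2,2-dimethyl-1,3-dioxolane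
Product: 25 (14S)-14,15-O-isopropylidenelabda-7,13(16)-diene-14,15-diol, via alkylzinc iodide 24 (not isolated)
Conditions: activated Zn dust, THF, 40 °C; then 23, Pd(dppf)Cl2 (5 mol %), THF, 50 °C
Reagents that add atoms: none
Why: Negishi sp3–sp2 cross-coupling of the primary alkylzinc iodide with the vinyl bromide forms C12–C13, sets the 1,1-disubstituted alkene directly and leaves C14 untouched.

Step 16
Reactants: 25 the acetonide
Product: 26 (14S)-labda-7,13(16)-diene-14,15-diol
Conditions: AcOH–H2O–THF (3:1:1), 40 °C
Reagents that add atoms: none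
Why: Mild acid hydrolysis of the isopropylidene acetal frees the 1,2-diol under conditions too weak to protonate either alkene.

Step 17
Reactants: 26 (14S)-labda-7,13(16)-diene-14,15-diol
Product: 27 (14S)-labda-7,13(16)-diene-14,15-diyl diacetate (CNP0289003.1)
Conditions: Ac2O, pyridine, DMAP (cat.), CH2Cl2, rt
Reagents that add atoms: acetic anhydride, CC(=O)OC(C)=O
Why: DMAP-catalysed acetylation esterifies both hydroxyl groups with retention at C14 and gives the target.

**Compound list**
1 | 3-[(tert-butyldimethylsilyl)oxy]propanal | CC(C)(C)[Si](C)(C)OCCC=O | starting material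
2 | 2-(triphenyl-λ5-phosphanylidene)propanal | CC(C=O)=P(c1ccccc1)(c1ccccc1)c1ccccc1 | starting material
3 | (E)-5-[(tert-butyldimethylsilyl)oxy]-2-methylpent-2-enal | CC(C)(C)[Si](C)(C)OCC/C=C(\C)C=O | intermediate
4 | pent-1-en-3-one | CCC(=O)C=C | starting material
5 | (Z)-tert-butyl(dimethyl)(penta-1,3-dien-3-yloxy)silane | C=C/C(O[Si](C)(C)C(C)(C)C)=C/C | intermediate
6 | 4-(TBSO)-6-[2-(TBSO)ethyl]-1,5-dimethylcyclohex-3-ene-1-carbaldehyde (C8 epimers) | CC(C)(C)[Si](C)(C)OCC[C@H]1C(C)C(O[Si](C)(C)C(C)(C)C)=CC[C@]1(C)C=O | intermediate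
7 | 6-[2-(TBSO)ethyl]-1,5-dimethyl-4-oxocyclohex-2-ene-1-carbaldehyde (C8 epimers) | CC(C)(C)[Si](C)(C)OCC[C@H]1C(C)C(=O)C=C[C@]1(C)C=O | intermediate
8 | 3,3-dimethyloxolan-2-one | CC1(C)CCOC1=O | starting material
9 | (3-carboxy-3-methylbutyl)triphenylphosphonium bromide | [Br-].OC(=O)C(C)(C)CC[P+](c1ccccc1)(c1ccccc1)c1ccccc1 | intermediate
10 | potassium 2,2-dimethyl-4-(triphenyl-λ5-phosphanylidene)butanoate (not isolated) | [K+].[O-]C(=O)C(C)(C)CC=P(c1ccccc1)(c1ccccc1)c1ccccc1 | intermediate
11 | potassium (Z)-5-{6-[2-(TBSO)ethyl]-1,5-dimethyl-4-oxocyclohex-2-en-1-yl}-2,2-dimethylpent-4-enoate (not isolated) | CC(C)(C)[Si](C)(C)OCC[C@H]1C(C)C(=O)C=C[C@]1(C)/C=C\CC(C)(C)C(=O)[O-].[K+] | intermediate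
12 | 12-(TBSO)-13,14,15,16-tetranor-5β-labd-1-en-7-one (C8 epimers) | CC(C)(C)[Si](C)(C)OCC[C@H]1C(C)C(=O)C[C@@H]2C(C)(C)CC=C[C@]12C | intermediate
13 | lithium C6=C7 enolate of 12 (not isolated) | CC(C)(C)[Si](C)(C)OCC[C@H]1C(C)C([O-])=C[C@@H]2C(C)(C)CC=C[C@]12C.[Li+] | intermediate
14 | 12-(TBSO)-13,14,15,16-tetranorlabda-1,5-dien-7-one (C8 epimers) | CC(C)(C)[Si](C)(C)OCC[C@H]1C(C)C(=O)C=C2C(C)(C)CC=C[C@]12C | intermediate
15 | 12-(TBSO)-13,14,15,16-tetranor-5α-labdan-7-one (C8 epimers) | CC(C)(C)[Si](C)(C)OCC[C@H]1C(C)C(=O)C[C@H]2C(C)(C)CCC[C@]12C | intermediate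
16 | 12-(TBSO)-13,14,15,16-tetranorlabd-7-en-7-yl trifluoromethanesulfonate | CC(C)(C)[Si](C)(C)OCC[C@H]1C(C)=C(OS(=O)(=O)C(F)(F)F)C[C@H]2C(C)(C)CCC[C@]12C | intermediate
17 | 12-(TBSO)-13,14,15,16-tetranorlabd-7-ene | CC(C)(C)[Si](C)(C)OCC[C@H]1C(C)=CC[C@H]2C(C)(C)CCC[C@]12C | intermediate
18 | 13,14,15,16-tetranorlabd-7-en-12-ol | OCC[C@H]1C(C)=CC[C@H]2C(C)(C)CCC[C@]12C | intermediate
19 | 12-iodo-13,14,15,16-tetranorlabd-7-ene | ICC[C@H]1C(C)=CC[C@H]2C(C)(C)CCC[C@]12C | intermediate
20 | (R)-2,2-dimethyl-1,3-dioxolane-4-carbaldehyde | O=C[C@H]1COC(C)(C)O1 | starting material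
21 | (S)-4-ethynyl-2,2-dimethyl-1,3-dioxolane | C#C[C@H]1COC(C)(C)O1 | intermediate
22 | diisobutyl{1-[(4R)-2,2-dimethyl-1,3-dioxolan-4-yl]ethenyl}alane (not isolated) | C=C([Al](CC(C)C)CC(C)C)[C@H]1COC(C)(C)O1 | intermediate
23 | (R)-4-(1-bromoethenyl)-2,2-dimethyl-1,3-dioxolane | C=C(Br)[C@H]1COC(C)(C)O1 | intermediate
24 | (13,14,15,16-tetranorlabd-7-en-12-yl)zinc iodide (not isolated) | I[Zn]CC[C@H]1C(C)=CC[C@H]2C(C)(C)CCC[C@]12C | intermediate
25 | (14S)-14,15-O-isopropylidenelabda-7,13(16)-diene-14,15-diol | C=C(CC[C@H]1C(C)=CC[C@H]2C(C)(C)CCC[C@]12C)[C@H]1COC(C)(C)O1 | intermediate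
26 | (14S)-labda-7,13(16)-diene-14,15-diol | C=C(CC[C@H]1C(C)=CC[C@H]2C(C)(C)CCC[C@]12C)[C@@H](CO)O | intermediate
27 | (5S,9S,10S,14S)-labda-7,13(16)-diene-14,15-diyl diacetate | C=C(CC[C@H]1C(C)=CC[C@H]2C(C)(C)CCC[C@]12C)[C@@H](COC(C)=O)OC(C)=O | target

**Step count**
- Total step count: 17.
- Longest linear sequence: 13 (steps 1, 3, 4, 6, 7, 8, 9, 10, 11, 12, 15, 16, 17).

**Steps most likely to fail**

1. Step 6.
   - What may go wrong: the basic ylide may enolise the enone instead of olefinating. The Z-geometry may erode, so that part of the material cannot cyclise. Energy transfer to the 4-vinylcyclohexenone chromophore may trigger photorearrangement faster than decarboxylation.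
   - Fallback: this path uses known chemistry in two isolated steps. It sets out from 7 and comes back at 12. The ylide from (3-methylbut-3-en-1-yl)triphenylphosphonium bromide (NaHMDS, THF, −78 °C) olefinates the aldehyde to the isolated (Z)-trienone F1. An iron-hydride hydrogen-atom-transfer reductive olefin coupling (Fe(acac)3, PhSiH3, EtOH, 60 °C) then generates the same C4 tertiary radical from the 1,1-disubstituted alkene. That radical closes C4–C5 in the 6-exo mode without light.

2. Step 3.
   - What may go wrong: turnover of the β-substituted α-methyl enal may be slow. The acidic catalyst may protodesilylate the diene. A stepwise Mukaiyama–Michael pathway may erode the enantioselectivity.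
   - Fallback: this path uses auxiliary control in place of catalysis. It sets out from 3 and comes back at 7, so step 4 is bypassed. Conjugate amination of pent-1-yn-3-one with trans-2,5-diphenylpyrrolidine, used as whichever enantiomer delivers the 10β-methyl series, gives the vinylogous amide F2. KHMDS/TBSCl converts it to the chiral 1-amino-3-silyloxydiene F3. An uncatalysed Diels–Alder reaction with 3 (toluene, rt → 40 °C) gives the cycloadduct F4. Brief treatment with dilute HCl in THF at 0 °C hydrolyses the silyl enol ether and expels the amine.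

3. Step 8.
   - What may go wrong: hydrogen uptake may be sluggish at the C5=C6 bond, which is flanked by two quaternary carbons. The facial discrimination at C5 may be incomplete.
   - Fallback: this path sets out from 14 and comes back at 15. A Birch-type dissolving-metal reduction (Li, NH3, THF, t-BuOH, −78 °C) is insensitive to steric shielding. It protonates the β-carbanion at C5 axially and gives the trans-fused enone-reduced ketone F5. Hydrogenation (H2, Pd/C) then has only the unhindered C1=C2 bond left to saturate.

Further compounds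
F1 | step 6 | (4S,5S)-5-[2-(TBSO)ethyl]-4,6-dimethyl-4-[(Z)-4-methylpenta-1,4-dien-1-yl]cyclohex-2-en-1-one | CC(C)(C)[Si](C)(C)OCC[C@H]1C(C)C(=O)C=C[C@]1(C)/C=C\CC(C)=C
F2 | step 3 | (E)-1-(trans-2,5-diphenylpyrrolidin-1-yl)pent-1-en-3-one (hand of the auxiliary not drawn in F2–F4) | c1ccccc1C1CCC(c2ccccc2)N1/C=C/C(=O)CC
F3 | step 3 | trans-1-[(1E,3Z)-3-(tert-butyldimethylsilyloxy)penta-1,3-dien-1-yl]-2,5-diphenylpyrrolidine | c1ccccc1C1CCC(c2ccccc2)N1/C=C/C(O[Si](C)(C)C(C)(C)C)=C/C
F4 | step 3 | 4-(TBSO)-6-[2-(TBSO)ethyl]-1,5-dimethyl-2-(trans-2,5-diphenylpyrrolidin-1-yl)cyclohex-3-ene-1-carbaldehyde | CC(C)(C)[Si](C)(C)OCC[C@H]1C(C)C(O[Si](C)(C)C(C)(C)C)=CC(N2C(c3ccccc3)CCC2c2ccccc2)[C@]1(C)C=O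
F5 | step 8 | 12-(TBSO)-13,14,15,16-tetranor-5α-labd-1-en-7-one | CC(C)(C)[Si](C)(C)OCC[C@H]1C(C)C(=O)C[C@H]2C(C)(C)CC=C[C@]12C
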